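(The numbers in the tables come from a simulation on assumed constants; the scatter is artificial.)

If a flask's substrate lasts past the reading, target at the reading follows how far the catalyst has got; if it doesn't, target has stood unfed and losing for the remaining minutes. The crossing between these two cases is what we look for.

| flask | substrate | free catalyst | remark | time |
|---|---|---|---|---|
| Friday's | 0.63 M | 90 mM | run made earlier |  |
| Monday's | 2.6 M | 90 mM | run made earlier |  |
| Tuesday's | 1.8 M | 120 mM | run made earlier |  |
| north-west | 1.8 M | 150 mM |  | 12 min |
| north-east | 0.50 M | 200 mM |  | 12 min |
| north | 1.8 M | 30 mM |  | 12 min |
| south | 1.8 M | 90 mM |  | 12 min |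
| west | 1.2 M | 400 mM |  | 12 min |

- Friday's (time / min: target / %, substrate / %): 1.00: 4.5, 87.9; 2.00: 10.2, 79.5; 5.00: 27.5, 58.7; 12.0: 41.4, 23.3
- Monday's (time / min: target / %, substrate / %): 1.00: 1.9, 94.5; 2.00: 4.4, 91.6; 5.00: 11.4, 82.3; 12.0: 20.9, 62.6
- Tuesday's (time / min: target / %, substrate / %): 3.00: 12.2, 81.0; 6.00: 21.3, 64.8; 10.0: 31.6, 46.7; 12.0: 34.2, 38.8

(each reading ± 0.5 percentage points)

1. ranking by amount of target, in percent of the substrate charged, from high to low, at 12 min (north-west / north-east / north / south / west)
2. the amount of target, in percent of the substrate charged of the flask you put first, at 12 min
3. the amount of target, in percent of the substrate charged of the flask you put last, at 12 min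

The loss shows in Friday's run, where substrate plus target falls from 92.4% to 64.7%. The feed shows in w, the substrate lost per minute per free catalyst charged (the turnover frequency). We read w as 0.511 /min in Friday's run near 0.462 M, 0.703 /min in Tuesday's near 1.08 M, and 0.813 /min in Monday's near 1.88 M.

Call [substrate] at the charge divided by w times [free catalyst] at the charge the spending time; for north, with Monday's w, it is 73.8 min. Each flask borrows w from the run whose [substrate] over the reading window lies nearest the flask's charge.

| flask | w from | spending time | asked time / spending time |
|---|---|---|---|
| north | Monday's | 73.8 min | 0.163 |
| south | Monday's | 24.6 min | 0.488 |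
| north-west | Monday's | 14.8 min | 0.813 |
| west | Tuesday's | 4.27 min | 2.81 |
| north-east | Friday's | 4.89 min | 2.45 |

The top rows stand before the crossing. For north we multiply the last column by the share of lost substrate that Tuesday's run held as target at its last reading, 55.9%. North then gives 9.09%, and we put it last. South comes above it, since its spending time is shorter than north's. North-west has a spending time a little longer than Friday's own 13.7 min, so we expect just under Friday's 41.4%.

West and north-east are past the crossing. We judge that they stand above north-west, but below 55.9%. We put north-east first, since its spending time is longer than west's, which leaves target in north-east fewer unfed minutes.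

The forecast gives the same order, north-east > west > north-west > south > north, with 46% and 10%, on the ground that “Yield is therefore conversion discounted by the time target sits around”.

The flask gives north-east > west > north-west > south > north, with 48.5% first and 9.34% last. With the path between target and isomer of the product struck out both ways, north-east reads 98.1% instead. For north, the asked time over the spending time gives 16.3% of the substrate lost, and the flask has lost 17.0%.

    substrate + free catalyst → catalyst intermediate A (k = 0.0390 /M/s)
    catalyst intermediate A → catalyst intermediate B (k = 0.0590 /s)
    catalyst intermediate B → free catalyst + target (k = 0.0240 /s)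
    target ⇌ isomer of the product (K = 1.90, k = 0.00220 /s)

Left to 50 min, north is still short of its spending time, so the reckoning leaves 32.2% of the substrate. The computed flask holds 38% unbound, with 24.7% target.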